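The route rests on cutting the bond between benzylic C7 of the heptanone chain and C1 of the catechol ring (ring B). The key step exploits the fact that C5(OH)–C6–C7 is an acrolein unit. In the precursor, C6=C7 is a terminal vinyl group on the finished, enantiopure β-hydroxy ketone. Its unhindered CH2 terminus C7 takes up the aryl group of 1,2-bis(benzyloxy)-4-iodobenzene (iodine para to O4 of ring B) in a silver-assisted Mizoroki–Heck reaction. One operation joins both halves without protecting the C5 carbinol or the C3 ketone. The resulting styrene carries only hydrogen-labile extras, so C6=C7 and three benzyl ethers fall together in the final hydrogenation.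

Key step: step 5

Remark: the chain is numbered C1 (on guaiacyl ring A) to C7 (on catechol ring B). The target is (5R). The same spatial arrangement is named (5S) as long as C6 is an alkene carbon, because C6 then outranks C4. Compounds 1, 3 and 7 are taken as commercial.

Step 1
Reactants: 1 zingerone, 4-(4-hydroxy-3-methoxyphenyl)butan-2-one
Product: 2 4-[4-(benzyloxy)-3-methoxyphenyl]butan-2-one
Conditions: BnBr (1.1 equiv), K2CO3 (1.5 equiv), DMF, rt
Reagents that add atoms: benzyl bromide BrCc1ccccc1
Why: Williamson ether synthesis: K2CO3 deprotonates only the phenol of 1, whose phenoxide displaces bromide, and the benzyl ether removes the acidic proton before the enolate step yet falls in the final hydrogenation.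

Step 2
Reactants: 2 4-[4-(benzyloxy)-3-methoxyphenyl]butan-2-one; 3 acrolein
Product: 5 (±)-1-[4-(benzyloxy)-3-methoxyphenyl]-5-hydroxyhept-6-en-3-one, via kinetic lithium enolate 4 (not isolated)
Conditions: LDA (1.05 equiv), THF, −78 °C; then 3 (1.2 equiv), −78 °C; sat. aq NH4Cl
Reagents that add atoms: none
Why: Directed aldol addition: LDA at −78 °C removes a proton of the less hindered methyl group (C4) under kinetic control and the lithium enolate adds 1,2 to the aldehyde of acrolein, which creates C5 as a racemate that step 3 resolves.

Step 3
Reactants: 5 (±)-1-[4-(benzyloxy)-3-methoxyphenyl]-5-hydroxyhept-6-en-3-one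
Product: 6 (5S)-1-[4-(benzyloxy)-3-methoxyphenyl]-5-hydroxyhept-6-en-3-one
Conditions: Ti(OiPr)4 (0.2 equiv), D-(−)-diisopropyl tartrate (0.25 equiv), t-BuOOH (0.6 equiv, in decane), 4 Å MS, CH2Cl2, −20 °C
Reagents that add atoms: none
Why: Sharpless asymmetric epoxidation run as a kinetic resolution: with the D-(−)-tartrate titanium catalyst the (5R)-allylic alcohol is the fast-reacting enantiomer and is consumed as its erythro epoxy alcohol, so that at slightly more than half conversion the slow (5S)-alcohol 6, which holds the C5 configuration of the target, should remain in high enantiomeric purity and is separated by chromatography.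

Step 4
Reactants: 7 1,2-bis(benzyloxy)benzene
Product: 8 1,2-bis(benzyloxy)-4-iodobenzene
Conditions: NIS (1.05 equiv), CF3CO2H (0.1 equiv), MeCN, rt, dark
Reagents that add atoms: N-iodosuccinimide O=C1CCC(=O)N1I
Why: Electrophilic aromatic iodination: the two positions para to a benzyloxy group are equivalent by symmetry and are more activated and less hindered than all others, so one mono-iodide should result.

Step 5
Reactants: 6 (5S)-1-[4-(benzyloxy)-3-methoxyphenyl]-5-hydroxyhept-6-en-3-one; 8 1,2-bis(benzyloxy)-4-iodobenzene
Product: 9 (5S,6E)-1-[4-(benzyloxy)-3-methoxyphenyl]-7-[3,4-bis(benzyloxy)phenyl]-5-hydroxyhept-6-en-3-one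
Conditions: Pd(OAc)2 (5 mol %), AgOAc (1.2 equiv), DMF, 50 °C, N2, dark
Reagents that add atoms: none
Why: Zerovalent palladium formed in situ inserts into the C–I bond of 8, AgOAc strips iodide to leave a cationic arylpalladium species, the vinyl group of 6 binds, syn-carbopalladation places the aryl group on C7 and palladium on C6, and syn β-hydride elimination of a C7–H gives the (E)-styrene while acetate takes up the proton. The closest known reaction type is the silver-assisted Mizoroki–Heck arylation of free secondary allylic alcohols, which delivers β-aryl allylic alcohols instead of β-aryl ketones. No ring is closed and no stereocenter is made; C5 keeps its S configuration because neither its C–O nor its C–H bond takes part, and the alkene geometry is erased in step 6. Regioselectivity for C7 over C6 follows from the unsubstituted terminus set against the branched, carbinol-bearing C6. The critical selectivity is the direction of β-hydride elimination: the C5 hydroxyl bound to the cationic metal should turn C5–H out of the syn-coplanar alignment, loss of the benzylic C7–H leads to the conjugated product, and fast, irreversible capture of the palladium hydride by AgOAc should suppress re-addition and chain walking toward C5. The nearly neutral medium at moderate temperature should spare the β-hydroxy ketone from retro-aldol cleavage and dehydration, and the aryl C–I bond is the only site open to oxidative addition.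

Step 6
Reactants: 9 (5S,6E)-1-[4-(benzyloxy)-3-methoxyphenyl]-7-[3,4-bis(benzyloxy)phenyl]-5-hydroxyhept-6-en-3-one
Product: 10 (5R)-7-(3,4-dihydroxyphenyl)-5-hydroxy-1-(4-hydroxy-3-methoxyphenyl)heptan-3-one (target)
Conditions: H2 (1 atm), 10% Pd/C, EtOAc/EtOH, rt; work-up under N2
Reagents that add atoms: none
Why: Heterogeneous catalytic hydrogenation and hydrogenolysis: the styrene bond C6=C7 should be saturated first and the three aryl benzyl ethers then cleaved, while the dialkyl ketone and the by then unactivated C5 carbinol are inert, so C5 keeps its arrangement and is renamed R only because C6 now ranks below C4.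

Compound list
1 | zingerone, 4-(4-hydroxy-3-methoxyphenyl)butan-2-one | CC(=O)CCc1ccc(O)c(OC)c1 | starting material
2 | 4-[4-(benzyloxy)-3-methoxyphenyl]butan-2-one | CC(=O)CCc1ccc(OCc2ccccc2)c(OC)c1 | intermediate
3 | acrolein (prop-2-enal) | C=CC=O | starting material
4 | kinetic (terminal) lithium enolate of 2 | [Li]OC(=C)CCc1ccc(OCc2ccccc2)c(OC)c1 | intermediate
5 | (±)-1-[4-(benzyloxy)-3-methoxyphenyl]-5-hydroxyhept-6-en-3-one | COc1cc(CCC(=O)CC(O)C=C)ccc1OCc1ccccc1 | intermediate
6 | (5S)-1-[4-(benzyloxy)-3-methoxyphenyl]-5-hydroxyhept-6-en-3-one | COc1cc(CCC(=O)C[C@H](O)C=C)ccc1OCc1ccccc1 | intermediate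
7 | 1,2-bis(benzyloxy)benzene | c1ccc(COc2ccccc2OCc2ccccc2)cc1 | starting material
8 | 1,2-bis(benzyloxy)-4-iodobenzene | Ic1ccc(OCc2ccccc2)c(OCc2ccccc2)c1 | intermediate
9 | (5S,6E)-1-[4-(benzyloxy)-3-methoxyphenyl]-7-[3,4-bis(benzyloxy)phenyl]-5-hydroxyhept-6-en-3-one | COc1cc(CCC(=O)C[C@H](O)/C=C/c2ccc(OCc3ccccc3)c(OCc3ccccc3)c2)ccc1OCc1ccccc1 | intermediate
10 | (5R)-7-(3,4-dihydroxyphenyl)-5-hydroxy-1-(4-hydroxy-3-methoxyphenyl)heptan-3-one | COc1cc(CCC(=O)C[C@H](O)CCc2ccc(O)c(O)c2)ccc1O | target

Total step count: 6
Longest linear sequence: 5 steps (steps 1, 2, 3, 5 and 6)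

Steps most likely to fail

Step 5. β-Hydride elimination may run toward the carbinol carbon, or palladium hydride may re-add and walk along the chain, with loss of the C5 oxidation level and stereocenter. The free aldol may also undergo retro-aldol cleavage on heating. The fallback sets out from 6 and returns at 9, and it takes the carbinol out of play structurally. Compound 6 is silylated (TBSCl, imidazole, DMF, rt) to (5S)-1-[4-(benzyloxy)-3-methoxyphenyl]-5-[(tert-butyldimethylsilyl)oxy]hept-6-en-3-one F1, which can neither fragment nor bind the metal through oxygen. F1 is coupled with 8 in a neutral-pathway, ligand-free Mizoroki–Heck reaction (Pd(OAc)2, n-Bu4NCl, NaHCO3, DMF, 60 °C) to give (5S,6E)-1-[4-(benzyloxy)-3-methoxyphenyl]-7-[3,4-bis(benzyloxy)phenyl]-5-[(tert-butyldimethylsilyl)oxy]hept-6-en-3-one F2. Buffered desilylation (HF·pyridine, THF, 0 °C) then gives 9.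

Step 3. Epoxidation of the monosubstituted alkene is slow, and chelation of titanium by the β-hydroxy ketone may erode the rate difference between the enantiomers. The fallback sets out from 5 and returns at 6, and it replaces the oxidative resolution by an enzymatic acylative one. Immobilised Candida antarctica lipase B with vinyl acetate in MTBE at 30 °C should acylate the (5S)-enantiomer. This follows the empirical size rule for secondary alcohols, with vinyl as the small group and the keto-aryl chain as the large one. The product is (5S)-7-[4-(benzyloxy)-3-methoxyphenyl]-5-oxohept-1-en-3-yl acetate F3, which is separated from the unreacted alcohol. The same lipase in pH 7 phosphate buffer/MTBE hydrolyses F3 to 6 under neutral conditions that avoid β-elimination.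

Step 6. The cinnamyl-type C5–O bond may be hydrogenolysed, or the allylic alcohol may be isomerised on palladium, before the alkene is saturated. The fallback sets out from 9 and returns at 10, and it separates the two tasks. Metal-free diimide reduction (2-nitrobenzenesulfonyl hydrazide, Et3N, CH2Cl2, rt) saturates C6=C7 to give (5R)-1-[4-(benzyloxy)-3-methoxyphenyl]-7-[3,4-bis(benzyloxy)phenyl]-5-hydroxyheptan-3-one F4. F4 no longer has an activated C–O bond at C5. Hydrogenolysis of its three benzyl ethers (H2, Pd/C, EtOAc/EtOH, rt) gives 10.

Further compounds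
F1 | step 5 | (5S)-1-[4-(benzyloxy)-3-methoxyphenyl]-5-[(tert-butyldimethylsilyl)oxy]hept-6-en-3-one | COc1cc(CCC(=O)C[C@H](O[Si](C)(C)C(C)(C)C)C=C)ccc1OCc1ccccc1
F2 | step 5 | (5S,6E)-1-[4-(benzyloxy)-3-methoxyphenyl]-7-[3,4-bis(benzyloxy)phenyl]-5-[(tert-butyldimethylsilyl)oxy]hept-6-en-3-one | COc1cc(CCC(=O)C[C@H](O[Si](C)(C)C(C)(C)C)/C=C/c2ccc(OCc3ccccc3)c(OCc3ccccc3)c2)ccc1OCc1ccccc1
F3 | step 3 | (5S)-7-[4-(benzyloxy)-3-methoxyphenyl]-5-oxohept-1-en-3-yl acetate | COc1cc(CCC(=O)C[C@H](OC(C)=O)C=C)ccc1OCc1ccccc1
F4 | step 6 | (5R)-1-[4-(benzyloxy)-3-methoxyphenyl]-7-[3,4-bis(benzyloxy)phenyl]-5-hydroxyheptan-3-one | COc1cc(CCC(=O)C[C@H](O)CCc2ccc(OCc3ccccc3)c(OCc3ccccc3)c2)ccc1OCc1ccccc1
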